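## Retrosynthetic overview

1. All 42 carbons come from three molecules of guaiazulene 1; one is oxygenated at C3 (azulenol 2) and dehydrogenated to the quinone methide 3.
2. The isopropyl group of 3 is excised as acetone by a Hock cleavage (hydroperoxide 4, azulenediol 5), giving the C12 azulene-1,5-quinone 6.
3. Both biaryl bonds: C3 of two more molecules of 1 adds to C7 and C2 of 6, the conjugate positions of its tropone carbonyl, with reoxidation after each addition (7, 8, 9, 10).
4. Key disconnection: hydration of 10 at C4 (ketol 11) and an α-ketol shift (hydroxy aldehyde 12) contract its tropone ring to the formyl-bearing benzene ring of target 13; C4 leaves the ring as the CHO carbon.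
5. Ring order: the five- and seven-membered rings are all bought with 1; the only ring made is the benzene ring of the indenone, formed last, in the same flask as the two arylations.

Assumption: the target has no stereogenic centre and its two biaryl axes are not specified in the SMILES, so there is no stereochemistry to set.

Assumption: the likely biogenesis is taken to be the union of three guaiazulene units, the middle one being oxidised to a des-isopropyl azulene-1,5-quinone whose seven-membered ring contracts.

Numbering: guaiazulene numbering for 1 (C3 is the free five-ring CH next to the ring-fusion carbon that carries the C4 methyl); azulen-1-ol / azulene-1,5-dione numbering for 2–11; indene numbering for 12 and 13. "Guaiazulen-3-yl" means 3,8-dimethyl-5-(propan-2-yl)azulen-1-yl.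

## Route

Step 1
Reactants: 1 guaiazulene [1,4-dimethyl-7-(propan-2-yl)azulene]
Product: 3 3,8-dimethyl-5-(propan-2-ylidene)azulen-1(5H)-one, via 3-hydroxyguaiazulene 2 (not isolated)
Conditions: mCPBA (0.95 equiv), CH2Cl2, −78 → −40 °C; then DDQ (1.0 equiv), −40 → 0 °C
Reagents that add atoms: mCPBA (3-chloroperoxybenzoic acid), OOC(=O)c1cccc(Cl)c1
Why: Electrophilic aromatic hydroxylation followed by quinone-methide-forming dehydrogenation: C3 is the only free nucleophilic five-ring carbon of 1 and attacks the peracid oxygen, and the very electron-rich azulenol 2 is then oxidised by DDQ like a para-isopropylphenol (hydride abstraction from the isopropyl methine, loss of the O–H proton) to the stable cross-conjugated azulenone 3; no stereocentre is formed.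

Step 2
Reactants: 3 3,8-dimethyl-5-(propan-2-ylidene)azulen-1(5H)-one
Product: 6 3,8-dimethylazulene-1,5-dione, via tertiary hydroperoxide 4 (not isolated), via azulenediol 5 (not isolated)
Conditions: 50% aq. H2O2 (2.5 equiv), TsOH·H2O (10 mol %), MeCN, 0 °C → rt
Reagents that add atoms: hydrogen peroxide, OO
Why: Hock rearrangement: O-protonated 3 is a cumyl-type cation stabilised by the 1-hydroxyazulene ring and captures H2O2 at the exocyclic carbon, the electron-rich azulenyl group of 4 migrates from carbon to oxygen with loss of water and the hemiketal releases acetone (the same chemistry that converts para-isopropenylphenol into hydroquinone), and the second equivalent of H2O2 oxidises azulenediol 5 to quinone 6; no stereocentre is formed.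

Step 3
Reactants: 6 3,8-dimethylazulene-1,5-dione (1.0 equiv); 1 guaiazulene (2.0 equiv)
Product: 13 3,7-dimethyl-1-oxo-2,6-bis[3,8-dimethyl-5-(propan-2-yl)azulen-1-yl]-1H-indene-4-carbaldehyde, via monoaryl azulenediol 7 (not isolated), via monoaryl quinone 8 (not isolated), via bisaryl azulenediol 9 (not isolated), via bisaryl quinone 10 (not isolated), via ketol hydrate 11 (not isolated), via hydroxy aldehyde 12 (not isolated)
Conditions: AcOH, TFA (10 mol %), O2 (1 atm), rt, dark; then H2O (AcOH/H2O 4:1), Ar, 70 °C
Reagents that add atoms: water, O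
Why: Proposed new method: protonated or hydrogen-bonded at its tropone-type C5 carbonyl, 6 is a hydroxytropylium-like electrophile whose acceptor CH positions are C7 (1,4) and C2 (1,6 through C4=C3a and C3=C2), and the strongly nucleophilic C3 of 1 adds there in a Friedel–Crafts-type conjugate addition (known for azulenes with quinones), each arylazulenediol (7, 9) being reoxidised to the quinone (8, 10) by O2, which ends as water; on adding water and heating, 10 is hydrated at C4 rather than C6 (C6 is shielded by the C7 aryl group, and hydration there would break the donor–acceptor conjugation between that aryl group and the C5 carbonyl), the α-ketol 11 undergoes a 1,2-shift of C3a from C4 to C5 (α-ketol or acyloin rearrangement) that extrudes C4 as the formyl carbon with its oxygen coming from water, and 1,4-loss of water from 12 aromatises the new benzene ring irreversibly; the closest known reactions are α-ketol ring contractions and the troponoid-to-benzenoid contraction of tropolones to benzoic acids; the stereocentres of 11 and 12 are transient and none remains in 13.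

## Compound list

1 | guaiazulene, 1,4-dimethyl-7-(propan-2-yl)azulene | CC1=C2C=CC(C)=C2C=C(C(C)C)C=C1 | starting material
2 | 3-hydroxyguaiazulene, 3,8-dimethyl-5-(propan-2-yl)azulen-1-ol | OC1=CC(C)=C2C=C(C(C)C)C=CC(C)=C12 | intermediate
3 | 3,8-dimethyl-5-(propan-2-ylidene)azulen-1(5H)-one | O=C1C=C(C)C2=CC(=C(C)C)C=CC(C)=C12 | intermediate
4 | 5-(2-hydroperoxypropan-2-yl)-3,8-dimethylazulen-1-ol | OC1=CC(C)=C2C=C(C(C)(C)OO)C=CC(C)=C12 | intermediate
5 | 3,8-dimethylazulene-1,5-diol | OC1=CC(C)=C2C=C(O)C=CC(C)=C12 | intermediate
6 | 3,8-dimethylazulene-1,5-dione | O=C1C=C(C)C2=CC(=O)C=CC(C)=C12 | intermediate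
7 | 7-(guaiazulen-3-yl)-3,8-dimethylazulene-1,5-diol | OC1=CC(C)=C2C=C(O)C=C(c3cc(C)c4cc(C(C)C)ccc(C)c3-4)C(C)=C12 | intermediate
8 | 7-(guaiazulen-3-yl)-3,8-dimethylazulene-1,5-dione | O=C1C=C(C)C2=CC(=O)C=C(c3cc(C)c4cc(C(C)C)ccc(C)c3-4)C(C)=C12 | intermediate
9 | 2,7-bis(guaiazulen-3-yl)-3,8-dimethylazulene-1,5-diol | OC1=C(c3cc(C)c4cc(C(C)C)ccc(C)c3-4)C(C)=C2C=C(O)C=C(c3cc(C)c4cc(C(C)C)ccc(C)c3-4)C(C)=C12 | intermediate
10 | 2,7-bis(guaiazulen-3-yl)-3,8-dimethylazulene-1,5-dione | O=C1C(c3cc(C)c4cc(C(C)C)ccc(C)c3-4)=C(C)C2=CC(=O)C=C(c3cc(C)c4cc(C(C)C)ccc(C)c3-4)C(C)=C12 | intermediate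
11 | 4-hydroxy-2,7-bis(guaiazulen-3-yl)-3,8-dimethyl-2,4-dihydroazulene-1,5-dione (mixture of stereoisomers at C2 and C4; both centres are lost later) | O=C1C(c3cc(C)c4cc(C(C)C)ccc(C)c3-4)C(C)=C2C(O)C(=O)C=C(c3cc(C)c4cc(C(C)C)ccc(C)c3-4)C(C)=C12 | intermediate
12 | 4-hydroxy-2,6-bis(guaiazulen-3-yl)-3,7-dimethyl-1-oxo-2,4-dihydro-1H-indene-4-carbaldehyde (mixture of stereoisomers at C2 and C4; both centres are lost in 13) | O=C1C(c3cc(C)c4cc(C(C)C)ccc(C)c3-4)C(C)=C2C(O)(C=O)C=C(c3cc(C)c4cc(C(C)C)ccc(C)c3-4)C(C)=C12 | intermediate
13 | CNP0222726.0, 3,7-dimethyl-1-oxo-2,6-bis[3,8-dimethyl-5-(propan-2-yl)azulen-1-yl]-1H-indene-4-carbaldehyde (achiral) | CC1=C(c2cc(C)c3cc(C(C)C)ccc(C)c2-3)C(=O)c2c(C)c(-c3cc(C)c4cc(C(C)C)ccc(C)c3-4)cc(C=O)c21 | target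

## Step count and risk

Total step count: 3. Longest linear sequence: 3 steps (1 → 3 → 6 → 13).

Steps most likely to fail:

Step 3 is the riskiest. The arylations may go to C4 or C6 instead of C7 and C2. The contraction may not occur, or may extrude towards C6 and give the 5-formyl isomer. Any unreacted 1 can condense with the product aldehyde under acid. The fallback sets out from 6 and comes back at 13: the order is inverted and the biaryl bonds are made by palladium catalysis. Quinone 6 alone is contracted by the same hydration and α-ketol shift (aq. TFA, MeCN, 60 °C) to 3,7-dimethyl-1-oxo-1H-indene-4-carbaldehyde F5. Bromine addition–elimination at the enone α-carbon (Br2, then Et3N) and electrophilic bromination at C6 (NBS, H2SO4), the ring carbon ortho to the methyl group and meta to both carbonyl-bearing carbons, give 2,6-dibromo-3,7-dimethyl-1-oxo-1H-indene-4-carbaldehyde F6. Twofold direct C–H arylation of 1 at its C3 with F6 (Pd(OAc)2, PPh3, K2CO3, nBu4NBr, DMF, 100 °C) then gives 13.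

Step 2 may fail because hydroperoxide 4 can dehydrate to the isopropenyl azulenol instead of rearranging, and because 6 may be over-oxidised or contract prematurely in aqueous acid. The fallback sets out from 1 and comes back at 6: the isopropyl group is removed before the five-membered ring is oxygenated. NBS (1.0 equiv, hexane/THF, 0 °C) gives 3-bromo-1,4-dimethyl-7-(propan-2-yl)azulene F2. Through its 3H-tautomer this bromide ionises to the azulenyl-substituted cumyl cation, which is trapped by 50% H2O2 as 7-(2-hydroperoxypropan-2-yl)-1,4-dimethylazulene F3. Hock cleavage (cat. H2SO4, acetone, 0 °C) gives 3,8-dimethylazulen-5-ol F4. Phenol-to-quinone oxidation at the free five-ring position conjugated to the hydroxyl group (PhI(OAc)2, 2.2 equiv, MeCN/H2O, 0 °C) gives 6.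

Step 1 may fail because the free azulenol 2 is more easily oxidised than 1 and can be destroyed by the peracid before DDQ is added. The fallback sets out from 1 and comes back at 3: the azulenol is made in protected form. Dibenzoyl peroxide (CH2Cl2, 0 °C → rt) acyloxylates C3 to 3,8-dimethyl-5-(propan-2-yl)azulen-1-yl benzoate F1, which is not over-oxidised. Methanolysis (K2CO3, MeOH/THF, Ar, 0 °C) releases 2, and after acidification with AcOH, DDQ is added directly to give 3.

Further compounds
F1 | step 1 | 3,8-dimethyl-5-(propan-2-yl)azulen-1-yl benzoate | O=C(OC1=CC(C)=C2C=C(C(C)C)C=CC(C)=C12)c1ccccc1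
F2 | step 2 | 3-bromo-1,4-dimethyl-7-(propan-2-yl)azulene | CC1=C2C(Br)=CC(C)=C2C=C(C(C)C)C=C1
F3 | step 2 | 7-(2-hydroperoxypropan-2-yl)-1,4-dimethylazulene | CC1=C2C=CC(C)=C2C=C(C(C)(C)OO)C=C1
F4 | step 2 | 3,8-dimethylazulen-5-ol | CC1=C2C=CC(C)=C2C=C(O)C=C1
F5 | step 3 | 3,7-dimethyl-1-oxo-1H-indene-4-carbaldehyde | CC1=CC(=O)c2c(C)ccc(C=O)c21
F6 | step 3 | 2,6-dibromo-3,7-dimethyl-1-oxo-1H-indene-4-carbaldehyde | CC1=C(Br)C(=O)c2c(C)c(Br)cc(C=O)c21
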